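## Retrosynthetic overview
1. The three angelates go on last: C8 by Mitsunobu inversion, C3 and C6 by mixed-anhydride acylation. Both oxiranes come from a (1(10)E,4Z)-cyclodecadienone, one by hydroxyl-directed and one by nucleophilic epoxidation.
2. The ten-membered ring comes from a five-atom ring expansion of a cyclopentane-1,3-dione. A C5 alkenyllithium adds to C6=O, retro-aldol cleavage breaks C6–C10, and the C9/C10 enolate is trapped and later oxidised to the E-enone.
3. C7 (isopropenyl) and the C8 oxygen are put on the five-membered ring first, by desymmetrising conjugate addition to the cyclopentenedione and then Rubottom oxidation.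
4. The side chain C1–C5 comes from a Michael addition to acrolein (C1–C3) and a Nozaki–Hiyama–Kishi coupling with a propyne-derived cis iodo/silyl propene (C4, C5, C15).
5. Ring order: purchased cyclopentane, then a transient cycloheptene (5/7 bicycle), then the cyclodecadiene, then the 4,5-oxirane, then the 1,10-oxirane.

Assumption: germacrane numbering is used for every intermediate (ring C1–C10, C14 on C10, C15 on C4, isopropenyl C11–C13 on C7). Isopropenylmagnesium bromide solution and (tributylstannyl)trimethylsilane are taken as purchased.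

## Route

Step 1
Reactants: 1 2-methylcyclopentane-1,3-dione; 2 acrolein
Product: 3 3-(1-methyl-2,5-dioxocyclopentyl)propanal
Conditions: H2O, 23 °C, 24 h
Reagents that add atoms: none
Why: Michael addition; the acidic 2-alkyl-1,3-dione adds to acrolein in water without base, which makes C10–C1 and the still non-stereogenic quaternary C10.

Step 2
Reactants: 4 propyne
Product: 6 (Z)-(2-iodoprop-1-en-1-yl)trimethylsilane, via cis-silylstannane 5 (not isolated)
Conditions: Me3SiSnBu3, Pd(PPh3)4 (2 mol %), THF, 65 °C, sealed tube; then I2, CH2Cl2, −78 → 0 °C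
Reagents that add atoms: (tributylstannyl)trimethylsilane CCCC[Sn](CCCC)(CCCC)[Si](C)(C)C; iodine II
Why: Silastannation with zerovalent palladium is a strict syn addition (tin internal, silicon terminal), and iododestannylation is faster than iododesilylation and goes with retention, so iodine and silicon end up cis.

Step 3
Reactants: 3 3-(1-methyl-2,5-dioxocyclopentyl)propanal; 6 (Z)-(2-iodoprop-1-en-1-yl)trimethylsilane
Product: 7 2-[(3S,4Z)-3-hydroxy-4-methyl-5-(trimethylsilyl)pent-4-en-1-yl]-2-methylcyclopentane-1,3-dione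
Conditions: CrCl2 (3 equiv), NiCl2 (2 mol %), chiral oxazoline–sulfonamide ligand (3.3 equiv), Et3N (3.3 equiv), THF, 23 °C; aqueous work-up
Reagents that add atoms: none
Why: Asymmetric Nozaki–Hiyama–Kishi coupling; the alkenylchromium species keeps its geometry and attacks only the aldehyde, and the ligand on trivalent chromium directs Re-face attack, which sets C3 as S.

Step 4
Reactants: 7 2-[(3S,4Z)-3-hydroxy-4-methyl-5-(trimethylsilyl)pent-4-en-1-yl]-2-methylcyclopentane-1,3-dione
Product: 8 tert-butyldimethylsilyl ether of 7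
Conditions: TBSCl, imidazole, DMF, 23 °C
Reagents that add atoms: tert-butyldimethylsilyl chloride CC(C)(C)[Si](C)(C)Cl
Why: Standard silyl ether protection; it shields the allylic alcohol from the later oxidants and organometallics and touches no stereocentre.

Step 5
Reactants: 8 tert-butyldimethylsilyl ether of 7
Product: 9 2-[(3S,4Z)-3-(tert-butyldimethylsilyloxy)-5-iodo-4-methylpent-4-en-1-yl]-2-methylcyclopentane-1,3-dione
Conditions: NIS (1.2 equiv), 2,6-lutidine (0.3 equiv), (CF3)2CHOH, 0 °C, 15 min
Reagents that add atoms: N-iodosuccinimide O=C1CCC(=O)N1I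
Why: Iododesilylation (electrophilic ipso substitution through the β-silyl cation) goes with retention in this ionising solvent, so iodine stays cis to C3.

Step 6
Reactants: 9 2-[(3S,4Z)-3-(tert-butyldimethylsilyloxy)-5-iodo-4-methylpent-4-en-1-yl]-2-methylcyclopentane-1,3-dione
Product: 10 the corresponding 2,2-disubstituted cyclopent-4-ene-1,3-dione
Conditions: IBX (2.5 equiv), DMSO/PhF, 75 °C
Reagents that add atoms: none
Why: IBX α,β-dehydrogenation through the enol; C7 and C8 are the only enolisable positions, so the symmetric ene-dione is the single product.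

Step 7
Reactants: 10 the 2,2-disubstituted cyclopent-4-ene-1,3-dione; 11 isopropenylmagnesium bromide
Product: 13 C7-isopropenyl adduct as its C9 tert-butyldimethylsilyl enol ether, via bromomagnesium enolate 12 (not isolated)
Conditions: 11 (1.2 equiv, slow addition), CuBr·SMe2 (5 mol %), chiral ferrocenyl diphosphine (6 mol %, the antipode that gives C7 as drawn), 2-MeTHF, −78 °C; then TBSOTf (1.5 equiv), −78 → −40 °C
Reagents that add atoms: tert-butyldimethylsilyl triflate CC(C)(C)[Si](C)(C)OS(=O)(=O)C(F)(F)F
Why: Copper-catalysed asymmetric conjugate addition of a Grignard reagent (desymmetrisation); the chiral copper complex picks one of the two diastereotopic alkene carbons and so sets C7, attack comes anti to the long C10 chain, and O-silylation fixes the regiodefined enolate.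

Step 8
Reactants: 13 C7-isopropenyl adduct as its C9 tert-butyldimethylsilyl enol ether
Product: 15 trans-8-silyloxy-7-isopropenyl dione, via siloxy epoxide 14 (not isolated)
Conditions: DMDO (1.05 equiv), acetone/CH2Cl2, −78 → 0 °C; silica gel
Reagents that add atoms: dimethyldioxirane CC1(C)OO1
Why: Rubottom oxidation; the electron-rich enol ether reacts before the other alkenes and from the face anti to the neighbouring isopropenyl group, and a 1,4-silyl shift gives the trans α-silyloxy ketone, which leaves C8 deliberately epimeric to the target.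

Step 9
Reactants: 15 trans-8-silyloxy-7-isopropenyl dione
Product: 19 ten-membered (4Z)-enone as its C9/C10 triethylsilyl enol ether, via alkenyllithium 16 (not isolated), via bicyclic aldolate 17 (not isolated), via ring-expanded enolate 18 (not isolated)
Conditions: t-BuLi (2.1 equiv), THF/Et2O/pentane, −100 °C, 5 min; DMPU, −78 → −20 °C, 1 h; TESCl, Et3N, −78 °C
Reagents that add atoms: triethylsilyl chloride CC[Si](CC)(CC)Cl
Why: Proposed new method: iodine–lithium exchange at −100 °C outruns carbonyl addition; the Z-alkenyllithium can reach the dione only from the face that carries its tether, where C9 is screened by the syn C8 silyloxy group while C6 has only H7 on that face, so it closes the seven-membered ring on C6; the crowded lithium aldolate, a β-oxido ketone with two adjacent fully substituted carbons, then cleaves C6–C10 by retro-aldol reaction (gain of enone conjugation, loss of the eclipsed C6–C10 bond), and the equilibrium is drained because only the enolate oxygen and not the hindered tertiary alkoxide is silylated, so the five-ring becomes a ten-ring with a Z-enone and a regiodefined enol ether in one flask (drawn with C1 and C8 cis, a geometry that step 11 erases); the closest known reaction types are the cyclisation of keto alkenyl iodides through alkenyllithiums, and addition/retro-aldol or Barbier/Grob ring enlargements of 2-substituted 1,3-dicarbonyl compounds, known for smaller insertions but not, as far as I know, for a five-atom alkenyl insertion into a cyclopentane-1,3-dione.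

Step 10
Reactants: 19 ten-membered (4Z)-enone as its C9/C10 triethylsilyl enol ether
Product: 20 (6R)-allylic alcohol
Conditions: i-Bu2AlH (1.2 equiv), toluene, −78 °C; Rochelle salt work-up
Reagents that add atoms: none
Why: Felkin–Anh 1,2-reduction; C9 is masked as its enol ether so C6 is the only carbonyl, and hydride comes from the ring periphery anti to the C7–C8 bond with the isopropenyl group next to the carbonyl oxygen, which gives the 6R alcohol.

Step 11
Reactants: 20 (6R)-allylic alcohol
Product: 21 (1(10)E,4Z)-dienone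
Conditions: Pd(OAc)2 (1.1 equiv), DMSO/MeCN, 23–40 °C
Reagents that add atoms: none
Why: Saegusa–Ito oxidation; the enolate of divalent palladium at C10 loses a C1 hydrogen by syn β-hydride elimination from the conformer with C2 anti to C9, which should favour the conjugated E-trisubstituted enone over the exocyclic methylene ketone.

Step 12
Reactants: 21 (1(10)E,4Z)-dienone
Product: 23 1,10:4,5-diepoxy ketone, via 4,5-monoepoxide 22 (not isolated)
Conditions: t-BuOOH (3 equiv), Ti(OiPr)4 (20 mol %), 4 Å MS, CH2Cl2, −20 °C; then DBU (1.5 equiv), 0 → 23 °C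
Reagents that add atoms: tert-butyl hydroperoxide CC(C)(C)OO
Why: In the titanium-alkoxide-directed allylic alcohol epoxidation, 1,3-allylic strain keeps H6 in the alkene plane and O6 on the outer face, which gives the threo 4,5-epoxide and spares the isopropenyl group; in the Weitz–Scheffer epoxidation that follows, the hydroperoxide anion adds to C1 from the periphery of the conformer that holds C14 on the side of the C7 substituent and closes to the trans epoxy ketone.

Step 13
Reactants: 23 1,10:4,5-diepoxy ketone
Product: 24 8-epi triol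
Conditions: Bu4NF/AcOH (1:1, 4 equiv), THF, 0 → 40 °C
Reagents that add atoms: none
Why: Buffered fluoride desilylation removes both silyl ethers without base-induced ketol shift, Payne migration or epimerisation.

Step 14
Reactants: 24 8-epi triol; 25 angelic acid
Product: 26 8-angelate 3,6-diol
Conditions: 25 (1.5 equiv), PPh3 (1.5 equiv), DIAD (1.5 equiv), toluene, 0 → 23 °C
Reagents that add atoms: none
Why: Mitsunobu esterification; only the α-ketol carbon C8 is activated for SN2 displacement while the two epoxy carbinols are hindered and inductively deactivated, so angelate should enter at C8 alone, with clean inversion to the natural 8R configuration and without Z/E isomerisation.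

Step 15
Reactants: 26 8-angelate 3,6-diol; 25 angelic acid
Product: 28 target CNP0154187.3, via mixed anhydride 27 (not isolated)
Conditions: 25 (6 equiv), 2,4,6-trichlorobenzoyl chloride (6 equiv), Et3N (6 equiv), toluene, 23 °C, 2 h; then 26, 75 °C
Reagents that add atoms: none
Why: Yamaguchi-type mixed-anhydride esterification without nucleophilic catalyst acylates the C3 and C6 alcohols with retention and keeps the angelate Z geometry.

## Compound list
1 | 2-methylcyclopentane-1,3-dione | CC1C(=O)CCC1=O | starting material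
2 | acrolein | C=CC=O | starting material
3 | 3-(1-methyl-2,5-dioxocyclopentyl)propanal | CC1(CCC=O)C(=O)CCC1=O | intermediate
4 | propyne | CC#C | starting material
5 | (Z)-trimethyl[2-(tributylstannyl)prop-1-en-1-yl]silane (Sn and Si cis) | C/C([Sn](CCCC)(CCCC)CCCC)=C/[Si](C)(C)C | intermediate
6 | (Z)-(2-iodoprop-1-en-1-yl)trimethylsilane (I and Si cis) | C/C(I)=C/[Si](C)(C)C | intermediate
7 | 2-[(3S,4Z)-3-hydroxy-4-methyl-5-(trimethylsilyl)pent-4-en-1-yl]-2-methylcyclopentane-1,3-dione | CC1(CC[C@H](O)/C(C)=C\[Si](C)(C)C)C(=O)CCC1=O | intermediate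
8 | C3 tert-butyldimethylsilyl ether of 7 | CC1(CC[C@H](O[Si](C)(C)C(C)(C)C)/C(C)=C\[Si](C)(C)C)C(=O)CCC1=O | intermediate
9 | 2-[(3S,4Z)-3-(tert-butyldimethylsilyloxy)-5-iodo-4-methylpent-4-en-1-yl]-2-methylcyclopentane-1,3-dione | CC1(CC[C@H](O[Si](C)(C)C(C)(C)C)/C(C)=C\I)C(=O)CCC1=O | intermediate
10 | 2-[(3S,4Z)-3-(tert-butyldimethylsilyloxy)-5-iodo-4-methylpent-4-en-1-yl]-2-methylcyclopent-4-ene-1,3-dione | CC1(CC[C@H](O[Si](C)(C)C(C)(C)C)/C(C)=C\I)C(=O)C=CC1=O | intermediate
11 | isopropenylmagnesium bromide | C=C(C)[Mg]Br | starting material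
12 | bromomagnesium C8=C9 enolate of the 1,4-adduct (isopropenyl cis to the C10 methyl, trans to the chain) | C[C@@]1(CC[C@H](O[Si](C)(C)C(C)(C)C)/C(C)=C\I)C(=O)[C@@H](C(C)=C)C=C1O[Mg]Br | intermediate
13 | 3-(tert-butyldimethylsilyloxy)-5-isopropenyl-2-methyl-2-(side chain of 9)cyclopent-3-en-1-one (isopropenyl cis to the ring methyl) | C[C@@]1(CC[C@H](O[Si](C)(C)C(C)(C)C)/C(C)=C\I)C(=O)[C@@H](C(C)=C)C=C1O[Si](C)(C)C(C)(C)C | intermediate
14 | C8–C9 siloxy epoxide of 13 (oxirane oxygen trans to isopropenyl) | C[C@@]1(CC[C@H](O[Si](C)(C)C(C)(C)C)/C(C)=C\I)C(=O)[C@@H](C(C)=C)[C@@H]2O[C@]12O[Si](C)(C)C(C)(C)C | intermediate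
15 | 4-(tert-butyldimethylsilyloxy)-5-isopropenyl-2-methyl-2-(side chain of 9)cyclopentane-1,3-dione (isopropenyl cis to methyl, silyloxy trans to isopropenyl) | C[C@@]1(CC[C@H](O[Si](C)(C)C(C)(C)C)/C(C)=C\I)C(=O)[C@@H](C(C)=C)[C@H](O[Si](C)(C)C(C)(C)C)C1=O | intermediate
16 | (Z)-C5 alkenyllithium from 15 | C[C@@]1(CC[C@H](O[Si](C)(C)C(C)(C)C)/C(C)=C\[Li])C(=O)[C@@H](C(C)=C)[C@H](O[Si](C)(C)C(C)(C)C)C1=O | intermediate
17 | cis-fused bicyclo[5.3.0]decenone lithium C6 alkoxide (oxide, C10 methyl and isopropenyl on one face) | [Li+].C[C@@]12CC[C@H](O[Si](C)(C)C(C)(C)C)C(C)=C[C@]1([O-])[C@@H](C(C)=C)[C@H](O[Si](C)(C)C(C)(C)C)C2=O | intermediate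
18 | ten-membered lithium C9/C10 enolate with (4Z)-en-6-one | [Li+].C=C(C)[C@@H]1C(=O)/C=C(C)\[C@@H](O[Si](C)(C)C(C)(C)C)CC/C(C)=C([O-])\[C@H]1O[Si](C)(C)C(C)(C)C | intermediate
19 | 3,8-bis(tert-butyldimethylsilyloxy)-9-(triethylsilyloxy)germacra-4Z,9,11-trien-6-one (C3 and C7 as in the target, C8 epimeric) | C=C(C)[C@@H]1C(=O)/C=C(C)\[C@@H](O[Si](C)(C)C(C)(C)C)CC/C(C)=C(O[Si](CC)(CC)CC)\[C@H]1O[Si](C)(C)C(C)(C)C | intermediate
20 | (6R)-alcohol from 19 | C=C(C)[C@@H]1[C@H](O)/C=C(C)\[C@@H](O[Si](C)(C)C(C)(C)C)CC/C(C)=C(O[Si](CC)(CC)CC)\[C@H]1O[Si](C)(C)C(C)(C)C | intermediate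
21 | 6-hydroxy-3,8-bis(tert-butyldimethylsilyloxy)germacra-1(10)E,4Z,11-trien-9-one | C=C(C)[C@@H]1[C@H](O)/C=C(C)\[C@@H](O[Si](C)(C)C(C)(C)C)C/C=C(C)/C(=O)[C@H]1O[Si](C)(C)C(C)(C)C | intermediate
22 | 4,5-monoepoxide of 21 (cis-oxirane, threo to the C6 hydroxyl) | C=C(C)[C@@H]1[C@H](O)[C@H]2O[C@@]2(C)[C@@H](O[Si](C)(C)C(C)(C)C)C/C=C(C)/C(=O)[C@H]1O[Si](C)(C)C(C)(C)C | intermediate
23 | 1,10:4,5-diepoxy-6-hydroxy-3,8-bis(tert-butyldimethylsilyloxy)germacr-11-en-9-one (8-epi) | C=C(C)[C@@H]1[C@H](O)[C@H]2O[C@@]2(C)[C@@H](O[Si](C)(C)C(C)(C)C)C[C@@H]2O[C@@]2(C)C(=O)[C@H]1O[Si](C)(C)C(C)(C)C | intermediate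
24 | 8-epi-1,10:4,5-diepoxy-3,6,8-trihydroxygermacr-11-en-9-one | C=C(C)[C@@H]1[C@H](O)[C@H]2O[C@@]2(C)[C@@H](O)C[C@@H]2O[C@@]2(C)C(=O)[C@H]1O | intermediate
25 | angelic acid, (Z)-2-methylbut-2-enoic acid | C/C=C(/C)C(=O)O | starting material
26 | 8-angeloyloxy-1,10:4,5-diepoxy-3,6-dihydroxygermacr-11-en-9-one (natural 8R) | C=C(C)[C@@H]1[C@H](O)[C@H]2O[C@@]2(C)[C@@H](O)C[C@@H]2O[C@@]2(C)C(=O)[C@@H]1OC(=O)/C(C)=C\C | intermediate
27 | angelic 2,4,6-trichlorobenzoic anhydride | C/C=C(/C)C(=O)OC(=O)c1c(Cl)cc(Cl)cc1Cl | intermediate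
28 | CNP0154187.3, (1S,3S,4S,5R,6S,7R,8R,10R)-3,6,8-triangeloyloxy-1,10:4,5-diepoxygermacr-11-en-9-one | C=C(C)[C@@H]1[C@H](OC(=O)/C(C)=C\C)[C@H]2O[C@@]2(C)[C@@H](OC(=O)/C(C)=C\C)C[C@@H]2O[C@@]2(C)C(=O)[C@@H]1OC(=O)/C(C)=C\C | target

## Step count and weak points
Total: 15 steps. Longest linear sequence: 14 steps (1, then 3–15); step 2 runs in parallel.

Step 9 (the new ring expansion) may stall at the aldolate, attack C9, or lose the alkenyllithium to proton transfer. The fallback sets out from 15 and comes back at 19. It runs the two events as separate known reactions with isolation in between. Iodine–lithium exchange with n-BuLi in THF at −78 °C, quenched with acetic acid after 5 min, stops at the neutral cis-fused bicyclic aldol F1; this is the known cyclisation of keto alkenyl iodides. The purified aldol is then opened by the known potassium-alkoxide retro-aldol fragmentation (KH, 18-crown-6, THF, 0 °C), and the enolate is silylated with TESCl to give 19.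

Step 7 (asymmetric conjugate addition of an alkenyl Grignard reagent to this ene-dione) may give low diastereoselectivity or 1,2-addition. The fallback sets out from 10 and comes back at 13. It replaces the nucleophile and the metal. A Hayashi–Miyaura 1,4-addition of potassium isopropenyltrifluoroborate with [RhCl(C2H4)2]2 and a chiral diene in toluene/H2O gives the protonated 7-isopropenyl dione F2. Kinetic deprotonation of the C8 methylene with LiN(SiMe3)2 at −78 °C, followed by TBSOTf, then gives 13.

Step 14 (site-selective Mitsunobu inversion on a triol) may be slow at the hindered C8 or may touch the epoxy carbinols. The fallback sets out from 23 and comes back at 28. It corrects C8 by making the C8–H bond last instead of by substitution.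
- In 23 the C9 ketone can enolise only toward C8. KN(SiMe3)2 (2.2 equiv, THF, −78 °C) followed by a cold solution of 2,6-di-tert-butylphenol should protonate the enolate from the open outer face, which turns the silyloxy group to the natural side and gives the 8R bis-silyl ether F3.
- Buffered Bu4NF/AcOH then gives the natural triol F4.
- A single threefold acylation of F4 with mixed anhydride 27 (toluene, 75 °C) gives 28.

## Further compounds
F1 | step 9 | cis-fused bicyclo[5.3.0]decenone aldol (C6 tertiary alcohol, neutral form of 17) | C[C@@]12CC[C@H](O[Si](C)(C)C(C)(C)C)C(C)=C[C@]1(O)[C@@H](C(C)=C)[C@H](O[Si](C)(C)C(C)(C)C)C2=O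
F2 | step 7 | 4-isopropenyl-2-methyl-2-(side chain of 9)cyclopentane-1,3-dione (isopropenyl cis to methyl) | C[C@@]1(CC[C@H](O[Si](C)(C)C(C)(C)C)/C(C)=C\I)C(=O)[C@@H](C(C)=C)CC1=O
F3 | step 14 | C8 epimer of 23 (natural 8R bis-silyl ether) | C=C(C)[C@@H]1[C@H](O)[C@H]2O[C@@]2(C)[C@@H](O[Si](C)(C)C(C)(C)C)C[C@@H]2O[C@@]2(C)C(=O)[C@@H]1O[Si](C)(C)C(C)(C)C
F4 | step 14 | natural 1,10:4,5-diepoxy-3,6,8-trihydroxygermacr-11-en-9-one | C=C(C)[C@@H]1[C@H](O)[C@H]2O[C@@]2(C)[C@@H](O)C[C@@H]2O[C@@]2(C)C(=O)[C@@H]1O
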